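**Plan**

- Numbering used: C1 = CHO, C2 = its α-carbon, C3–C5 = hydroxypropyl (OH on C3), ring = C6 (CH), C7 (alkylidene carbon), C8, C9, C10 (C–OH), C11 (quaternary), chain from C12. Enabling feature: the C10 oxygen and the C6 side chain are cis and 1,3 on the cyclohexane, so one 3,6-dihydro-2H-pyran (O–C10–C11–C6=C5–C4) can hold both, and C7=C2 is read as a former alkyne.
- Retrosynthetic cuts: C1 oxidation level; C4–C3 (hydroformylation); C2–C1 (alkenyllithium + CH2O); ring bond C6–C7 together with O–C4 (key step); C5=C4 (RCM) and O–C4 (allylation); C10–C11 (allylboration); C12–C13 (dianion alkylation).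
- Forward: the chain is joined first (prenol dianion + farnesyl bromide, then borylation). The C20 allylboronic acid and hept-5-yn-2-one give the acyclic C10/C11 pair, and RCM closes a temporary dihydropyran. Divalent titanium then closes the carbocycle at C6–C7 while opening the pyran, and C1 and C3 are added last.
- Stereochemistry: C10 and C11 come from a diol-catalysed, geometry-specific allylboration (2Z reagent, closed chair transition state). C6 comes from intramolecular delivery across the dihydropyran. The C7=C2 geometry comes from syn carbotitanation.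

Key step: step 7

Remark (assumption): the (R)-enantiomer of the diol catalyst in step 4 is taken to direct the allyl group to the Re face of the ketone, by analogy with methyl ketones in this catalyst class; if the sense is opposite, the (S)-diol is used.

**Route**

Step 1
Reactants: 1 prenol (3-methylbut-2-en-1-ol); 2 (2E,6E)-farnesyl bromide
Product: 4 (2Z,6E,10E)-geranylgeraniol, via dilithiated prenol 3 (not isolated)
Conditions: n-BuLi (2.2 equiv), TMEDA, Et2O/hexane, 0 °C → rt; then 2, −78 → 0 °C; then H2O
Reagents that add atoms: none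
Why: alkoxide-directed allylic lithiation of prenol should remove a proton from the methyl group cis to CH2OLi, and SN2 alkylation of the chelated allyllithium at its CH2 terminus by the primary allylic bromide (dianion alkylation) keeps the new chain cis to CH2OH, giving the 2Z alkene needed in step 4.

Step 2
Reactants: 4 (2Z,6E,10E)-geranylgeraniol
Product: 5 [(2Z,6E,10E)-3,7,11,15-tetramethylhexadeca-2,6,10,14-tetraen-1-yl]boronic acid
Conditions: B2(OH)4 (1.2 equiv), [Pd(MeCN)4](BF4)2 (1 mol %), DMSO/MeOH, rt, argon; extracted into toluene and used at once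
Reagents that add atoms: tetrahydroxydiboron, OB(O)B(O)O
Why: palladium-catalysed borylation of an allylic alcohol with tetrahydroxydiboron (allylic C–O to C–B substitution) should give the linear allylboronic acid, and γ,γ-disubstituted allylboronic acids are not expected to undergo 1,3-boron shift at room temperature, so the 2Z geometry is kept.

Step 3
Reactants: 6 pentane-2,4-dione; 7 1-bromobut-2-yne
Product: 9 hept-5-yn-2-one, via 3-(but-2-yn-1-yl)pentane-2,4-dione 8 (not isolated)
Conditions: K2CO3, EtOH, reflux
Reagents that add atoms: none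
Why: C-alkylation of the 1,3-diketone by the propargylic bromide followed by base-mediated retro-Claisen deacetylation in ethanol (alkylation/deacylation) should give the methyl ketone in one operation.

Step 4
Reactants: 5 the (2Z)-allylboronic acid; 9 hept-5-yn-2-one
Product: 11 (6S,7S,10E,14E)-7-ethenyl-6,7,11,15,19-pentamethylicosa-10,14,18-trien-2-yn-6-ol, via borate ester 10 (not isolated)
Conditions: (R)-3,3′-dibromo-1,1′-bi-2-naphthol (20 mol %), t-BuOH (3 equiv), 3 Å molecular sieves, toluene, 0 °C → rt; aq NaHCO3
Reagents that add atoms: none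
Why: diol-catalysed asymmetric allylboration of a ketone with a γ,γ-disubstituted allylboronic acid runs through a closed six-membered chair in which the pentynyl chain of the ketone is equatorial and its methyl group axial, while the 2Z reagent places the homofarnesyl chain axial and the methyl group equatorial on the γ-carbon, so C10 and C11 form together in the required relative configuration and the boron-bound chiral diol selects the Re face of the ketone (both centres S).

Step 5
Reactants: 11 the tertiary homoallylic alcohol
Product: 12 (6S,7S,10E,14E)-7-ethenyl-6,7,11,15,19-pentamethyl-6-(prop-2-en-1-yloxy)icosa-10,14,18-trien-2-yne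
Conditions: NaH, allyl bromide, Bu4NI (cat.), THF/DMF, 0 °C → rt
Reagents that add atoms: allyl bromide, C=CCBr
Why: Williamson etherification of the hindered tertiary alcohol with a reactive allylic halide should work under NaH at low temperature, conditions chosen to keep retro-allylation of the homoallylic alcohol slow.

Step 6
Reactants: 12 the allyl ether
Product: 13 (2S,3S)-2,3-dimethyl-2-(pent-3-yn-1-yl)-3-[(3E,7E)-4,8,12-trimethyltrideca-3,7,11-trien-1-yl]-3,6-dihydro-2H-pyran
Conditions: second-generation Grubbs catalyst RuCl2(=CHPh)(PCy3)(H2IMes) (5 mol %), CH2Cl2 (0.005 M), 40 °C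
Reagents that add atoms: none
Why: ring-closing metathesis should start at the unhindered allyl ether and close the six-membered ring onto the neopentyl vinyl group (helped by gem-disubstitution at both sp3 ring carbons) faster than enyne metathesis with the internal alkyne or metathesis with the trisubstituted alkenes.

Step 7
Reactants: 13 the dihydropyran alkyne
Product: 17 (1S,2S,3S,4Z)-3-ethenyl-4-(1-iodoethylidene)-1,2-dimethyl-2-[(3E,7E)-4,8,12-trimethyltrideca-3,7,11-trien-1-yl]cyclohexan-1-ol, via titanium–alkyne complex 14 (not isolated), via titanacyclopentene 15 (not isolated), via alkenyltitanium alkoxide 16 (not isolated)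
Conditions: Ti(OiPr)4 (1.3 equiv), i-PrMgCl (2.6 equiv), Et2O, −78 → −50 °C, 2 h; then −50 → 0 °C; then I2 (1.5 equiv), −78 → 0 °C; aq NaHCO3/Na2S2O3
Reagents that add atoms: iodine, II
Why: Proposed new method: the divalent titanium reagent Ti(OiPr)2(η2-propene), formed from Ti(OiPr)4 and two equivalents of i-PrMgCl, should exchange propene for the internal alkyne to give titanacyclopropene 14, whose Ti–C7 bond adds across the ring alkene C6=C5 to give titanacyclopentene 15, and β-alkoxide elimination of the ring oxygen (Ti on C5 anti-periplanar to the C4–O bond) then opens the pyran to alkenyltitanium alkoxide 16, which iodine cleaves with retention. The closest known reaction type is the intramolecular allylation of titanium–alkyne complexes by tethered allylic carbonates and ethers (carbotitanation then β-elimination), together with the zirconium-catalysed carbomagnesation and ring opening of cyclic allylic ethers; what is new is that the leaving oxygen is a ring member held by the tether. The cyclohexane closes in a 6-exo sense at both the alkyne and the alkene, through a chair–chair 2-oxabicyclo[3.3.1]nonane-like arrangement with the pentynyl arm axial on the pyran. C6 is set by this geometry alone, because the three-atom tether on C10 can reach C6 only on its own face of the pyran, so that in the carbocycle the vinyl group left on C6 and the C10 oxygen are cis. The C7=C2 geometry follows from syn addition of C6 and titanium across the alkyne, so iodine ends cis to C6 and the methyl group trans to it. The selectivity needed is complexation of the alkyne before any attack on the allylic ether or the three trisubstituted alkenes, which the higher affinity of the titanium reagent for alkynes at −50 °C and the poor leaving-group ability of a dialkyl allyl ether should secure.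

Step 8
Reactants: 17 the alkenyl iodide
Product: 19 (1S,2S,3R,4Z)-3-ethenyl-4-(1-hydroxypropan-2-ylidene)-1,2-dimethyl-2-[(3E,7E)-4,8,12-trimethyltrideca-3,7,11-trien-1-yl]cyclohexan-1-ol, via dilithio alkenyllithium alkoxide 18 (not isolated)
Conditions: t-BuLi (3.3 equiv), Et2O, −78 °C; then (CH2O)n (dry, excess), −78 → 0 °C; then H2O
Reagents that add atoms: formaldehyde (from paraformaldehyde), C=O
Why: iodine–lithium exchange of the tetrasubstituted alkenyl iodide (after deprotonation of the tertiary alcohol) should give a configurationally stable alkenyllithium that adds to formaldehyde with retention, so the hydroxymethyl group stays cis to C6.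

Step 9
Reactants: 19 the vinyl diol
Product: 21 (1S,2S,3R,4Z)-4-(1-hydroxypropan-2-ylidene)-3-(3-hydroxypropyl)-1,2-dimethyl-2-[(3E,7E)-4,8,12-trimethyltrideca-3,7,11-trien-1-yl]cyclohexan-1-ol, via hydroxy aldehyde 20 (not isolated)
Conditions: Rh(acac)(CO)2 (2 mol %), Xantphos (4 mol %), CO/H2 (1:1, 10 bar), toluene, 70 °C; then NaBH4, MeOH, 0 °C
Reagents that add atoms: carbon monoxide, [C-]#[O+]
Why: ligand-controlled linear-selective rhodium-catalysed hydroformylation should act only on the monosubstituted vinyl group (tri- and tetrasubstituted alkenes are inert under these conditions) and add the missing carbon C3 at the terminus, and borohydride reduction of the aldehyde in the same pot gives the primary alcohol.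

Step 10
Reactants: 21 the triol
Product: 22 iridal, (2Z)-2-[(2R,3S,4S)-4-hydroxy-2-(3-hydroxypropyl)-3,4-dimethyl-3-[(3E,7E)-4,8,12-trimethyltrideca-3,7,11-trien-1-yl]cyclohexylidene]propanal
Conditions: activated MnO2 (20 equiv), CH2Cl2, rt
Reagents that add atoms: none
Why: MnO2 oxidises allylic alcohols selectively (allylic oxidation), so only the tetrasubstituted allylic CH2OH should become the aldehyde, the saturated primary and the tertiary alcohol stay untouched, and the double-bond geometry is not affected.

**Compound list**

1 | prenol (3-methylbut-2-en-1-ol) | CC(C)=CCO | starting material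
2 | (2E,6E)-farnesyl bromide | CC(C)=CCC/C(C)=C/CC/C(C)=C/CBr | starting material
3 | dilithiated prenol (lithium alkoxide, CH2Li cis to CH2OLi; not isolated) | [Li]OC/C=C(C)\C[Li] | intermediate
4 | (2Z,6E,10E)-geranylgeraniol | CC(C)=CCC/C(C)=C/CC/C(C)=C/CC/C(C)=C\CO | intermediate
5 | [(2Z,6E,10E)-3,7,11,15-tetramethylhexadeca-2,6,10,14-tetraen-1-yl]boronic acid | CC(C)=CCC/C(C)=C/CC/C(C)=C/CC/C(C)=C\CB(O)O | intermediate
6 | pentane-2,4-dione | CC(=O)CC(C)=O | starting material
7 | 1-bromobut-2-yne | CC#CCBr | starting material
8 | 3-(but-2-yn-1-yl)pentane-2,4-dione (not isolated) | CC#CCC(C(C)=O)C(C)=O | intermediate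
9 | hept-5-yn-2-one | CC#CCCC(C)=O | intermediate
10 | borate ester of 11 (O–B(OH)2 on the tertiary oxygen; not isolated) | CC(C)=CCC/C(C)=C/CC/C(C)=C/CC[C@@](C)(C=C)[C@@](C)(OB(O)O)CCC#CC | intermediate
11 | (6S,7S,10E,14E)-7-ethenyl-6,7,11,15,19-pentamethylicosa-10,14,18-trien-2-yn-6-ol | CC(C)=CCC/C(C)=C/CC/C(C)=C/CC[C@@](C)(C=C)[C@@](C)(O)CCC#CC | intermediate
12 | (6S,7S,10E,14E)-7-ethenyl-6,7,11,15,19-pentamethyl-6-(prop-2-en-1-yloxy)icosa-10,14,18-trien-2-yne | CC(C)=CCC/C(C)=C/CC/C(C)=C/CC[C@@](C)(C=C)[C@@](C)(OCC=C)CCC#CC | intermediate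
13 | (2S,3S)-2,3-dimethyl-2-(pent-3-yn-1-yl)-3-[(3E,7E)-4,8,12-trimethyltrideca-3,7,11-trien-1-yl]-3,6-dihydro-2H-pyran | CC(C)=CCC/C(C)=C/CC/C(C)=C/CC[C@@]1(C)C=CCO[C@@]1(C)CCC#CC | intermediate
14 | diisopropoxytitanium η2-alkyne complex (titanacyclopropene) of 13 (not isolated) | CC(C)=CCC/C(C)=C/CC/C(C)=C/CC[C@@]1(C)C=CCO[C@@]1(C)CCC2=C(C)[Ti]2(OC(C)C)OC(C)C | intermediate
15 | tricyclic titanacyclopentene (C6–C7 formed, Ti on C2 and C5, pyran intact; not isolated) | CC(C)=CCC/C(C)=C/CC/C(C)=C/CC[C@@]1(C)[C@@H]2[C@@H]3CO[C@@]1(C)CCC2=C(C)[Ti]3(OC(C)C)OC(C)C | intermediate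
16 | ring-opened alkenyltitanium alkoxide (Ti on C2 and on the C10 oxygen, vinyl on C6; not isolated) | CC(C)=CCC/C(C)=C/CC/C(C)=C/CC[C@@]1(C)[C@H](C=C)/C2=C(/C)[Ti](OC(C)C)(OC(C)C)O[C@@]1(C)CC2 | intermediate
17 | (1S,2S,3S,4Z)-3-ethenyl-4-(1-iodoethylidene)-1,2-dimethyl-2-[(3E,7E)-4,8,12-trimethyltrideca-3,7,11-trien-1-yl]cyclohexan-1-ol | CC(C)=CCC/C(C)=C/CC/C(C)=C/CC[C@@]1(C)[C@H](C=C)/C(=C(/C)I)CC[C@]1(C)O | intermediate
18 | dilithio species from 17 (alkenyllithium at C2, lithium alkoxide at C10; not isolated) | CC(C)=CCC/C(C)=C/CC/C(C)=C/CC[C@@]1(C)[C@H](C=C)/C(=C(/C)[Li])CC[C@]1(C)O[Li] | intermediate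
19 | (1S,2S,3R,4Z)-3-ethenyl-4-(1-hydroxypropan-2-ylidene)-1,2-dimethyl-2-[(3E,7E)-4,8,12-trimethyltrideca-3,7,11-trien-1-yl]cyclohexan-1-ol | CC(C)=CCC/C(C)=C/CC/C(C)=C/CC[C@@]1(C)[C@H](C=C)/C(=C(/C)CO)CC[C@]1(C)O | intermediate
20 | hydroxy aldehyde (19 with the vinyl group turned into CH2CH2CHO; not isolated) | CC(C)=CCC/C(C)=C/CC/C(C)=C/CC[C@@]1(C)[C@H](CCC=O)/C(=C(/C)CO)CC[C@]1(C)O | intermediate
21 | (1S,2S,3R,4Z)-4-(1-hydroxypropan-2-ylidene)-3-(3-hydroxypropyl)-1,2-dimethyl-2-[(3E,7E)-4,8,12-trimethyltrideca-3,7,11-trien-1-yl]cyclohexan-1-ol | CC(C)=CCC/C(C)=C/CC/C(C)=C/CC[C@@]1(C)[C@H](CCCO)/C(=C(/C)CO)CC[C@]1(C)O | intermediate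
22 | iridal | CC(C)=CCC/C(C)=C/CC/C(C)=C/CC[C@@]1(C)[C@H](CCCO)/C(=C(/C)C=O)CC[C@]1(C)O | target

**Totals**

Total step count: 10. Longest linear sequence: 9 steps (steps 1, 2, 4, 5, 6, 7, 8, 9, 10); step 3 is a one-step side branch.

**Steps most likely to fail**

1. Step 7 (proposed new method). What may go wrong: the cis-disubstituted ring alkene may insert too slowly into the titanacyclopropene, so the complex is only protonated on work-up; or the divalent titanium may first add oxidatively into the allylic C–O bond of the pyran. Fallback with known chemistry, setting out from 11 and coming back at 17: the tertiary alcohol of 11 is silylated (Et3SiOTf, 2,6-lutidine) to the triethylsilyl ether F1. Cross-metathesis of its vinyl group with (Z)-but-2-ene-1,4-diyl diethyl dicarbonate (second-generation Hoveyda–Grubbs catalyst RuCl2(=CH-2-iPrOC6H4)(H2IMes)) gives the E allylic ethyl carbonate F2. Treatment with Ti(OiPr)4/2 i-PrMgCl and then iodine, the established intramolecular allylation of a titanium–alkyne complex by an open-chain allylic carbonate, closes the same C6–C7 bond and gives the silyl-protected alkenyl iodide F3. Bu4NF then gives 17. In this variant C6 rests only on the chair preference of an open-chain substrate, so separation of C6 epimers must be expected.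

2. Step 4. What may go wrong: the catalytic diol may discriminate poorly between the methyl and the pentynyl group of a dialkyl ketone; the hindered reagent may add slowly; the Z-geometry may erode during a long reaction. Fallback, setting out from 5 and coming back at 11: catalysis is replaced by reagent control with a covalently bound auxiliary. Boronic acid 5 is condensed (molecular sieves, toluene) with the matching enantiomer, taken as (R), of 3,3′-bis(trifluoromethyl)-1,1′-bi-2-naphthol to give the cyclic allylboronate F4. This more Lewis-acidic reagent adds to ketone 9 at −78 → −40 °C through the same chair and gives 11 after hydrolysis, with recovery of the diol.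

3. Step 1. What may go wrong: lithiation or alkylation may occur at the wrong allylic terminus of the dianion; farnesyl bromide may be attacked in the SN2′ sense; Z-selectivity may be lost. Fallback, setting out from 2 and coming back at 4, with the Z-geometry taken from a preformed alkenyl iodide: Kornblum oxidation of 2 (DMSO, NaHCO3) gives (2E,6E)-farnesal F5. Wittig methylenation (Ph3P=CH2) gives (3E,7E)-4,8,12-trimethyltrideca-1,3,7,11-tetraene F6. Hydroboration of its terminal double bond with 9-BBN gives the homofarnesyl borane F7. B-alkyl Suzuki coupling of F7 with (Z)-3-iodobut-2-en-1-ol (PdCl2(dppf), AsPh3, Cs2CO3, DMF/THF/H2O) gives 4.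

**Further compounds**

F1 | step 7 | triethylsilyl ether of 11 | CC(C)=CCC/C(C)=C/CC/C(C)=C/CC[C@@](C)(C=C)[C@@](C)(O[Si](CC)(CC)CC)CCC#CC
F2 | step 7 | E allylic ethyl carbonate from F1 (vinyl group turned into (E)-CH=CH–CH2–OCO2Et) | CC(C)=CCC/C(C)=C/CC/C(C)=C/CC[C@@](C)(/C=C/COC(=O)OCC)[C@@](C)(O[Si](CC)(CC)CC)CCC#CC
F3 | step 7 | triethylsilyl ether of 17 | CC(C)=CCC/C(C)=C/CC/C(C)=C/CC[C@@]1(C)[C@H](C=C)/C(=C(/C)I)CC[C@]1(C)O[Si](CC)(CC)CC
F4 | step 4 | (2Z,6E,10E)-geranylgeranylboronate of (R)-3,3′-bis(trifluoromethyl)-1,1′-bi-2-naphthol | CC(C)=CCC/C(C)=C/CC/C(C)=C/CC/C(C)=C\CB1Oc2c(C(F)(F)F)cc3ccccc3c2-c2c(O1)c(C(F)(F)F)cc1ccccc21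
F5 | step 1 | (2E,6E)-farnesal | CC(C)=CCC/C(C)=C/CC/C(C)=C/C=O
F6 | step 1 | (3E,7E)-4,8,12-trimethyltrideca-1,3,7,11-tetraene | CC(C)=CCC/C(C)=C/CC/C(C)=C/C=C
F7 | step 1 | 9-[(3E,7E)-4,8,12-trimethyltrideca-3,7,11-trien-1-yl]-9-borabicyclo[3.3.1]nonane | CC(C)=CCC/C(C)=C/CC/C(C)=C/CCB1C2CCCC1CCC2
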